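1. Late in Wednesday's run, which is the flask asked about, the starting material loses 8.5 percentage points between 40.0 min and 80.0 min.

- Wednesday's: starting material 0.020 M; partner 1 equiv; the very flask that is asked about, followed so far
- flask: starting material 0.020 M; partner 1.00 equiv; time 15 h

- Wednesday's (time / min: target / %, starting material / %): 6.00: 5.0, 87.0; 10.0: 7.4, 80.5; 20.0: 16.5, 68.8; 40.0: 25.6, 57.7; 80.0: 24.2, 49.2

(readings scatter by 0.5 percentage points)

* the best time, 15 h at the latest, for target
* the amount of target, in percent of the starting material charged, at that time
* the first time at which target reaches 13%, in the same percent

2. I turn the question round: for the starting material to be used up on 1.00 equiv while the target climbs towards 15 h, each starting material could cost at most one partner. The readings test this.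

3. With equal charges, [starting material] = [partner] at the start, so the first reading gives a rate of 0.0249 min⁻¹, in units of the charge, if the rate is first order in each.

4. Between the last two readings, the starting material falls at 0.00213 min⁻¹. Set against that rate, this leaves [partner] at 16.0% of its charge. So 1.81 partner went per starting material spent. I freeze this reading, the partner cost.

5. This flask stands above the needed value of one, so I expect partner to give out with the starting material near 44.6%. By the same cost, 8.29% of the partner remains at 80.0 min, so the partner cost places no top of the target. I read the top off the target readings instead: they stand at 25.6% at 40.0 min and 24.2% at 80.0 min, so I put it between those times, near 25.6%. Interpolating between the readings at 10.0 min and 20.0 min puts the first 13% near 16.2 min.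

6. The forecast gives 27% (25.5% to 29%) at 0.9 h (0.65 h to 1.3 h), the first 13% at 0.27 h (0.23 h to 0.31 h), and “no later recovery expected”.

7. The flask gives 25.8% at 0.949 h and the first 13% at 0.246 h.

    starting material + partner → intermediate A (k = 0.0210 M⁻¹ s⁻¹)
    intermediate A ⇌ intermediate B (K = 0.220, k = 1.40 × 10⁻⁴ s⁻¹)
    partner + intermediate A → target (k = 0.130 M⁻¹ s⁻¹)
    intermediate A → side product (k = 2.20 × 10⁻⁵ s⁻¹)
    target ⇌ isomer of the product (K = 2.40, k = 1.80 × 10⁻⁴ s⁻¹)

8. At 15.0 h this flask holds 44.4% starting material against my 44.6%, with partner, the limiting reagent, at 0%. The forward half-life of target to isomer of the product, 1.1 h, is shorter than the 15 h allowed, and at that time the flask holds 13.1% target and 31.4% isomer of the product. With 0.250 equiv of partner, the same cost puts the starting material at 86.2%, and that flask holds 82%.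

The runs are calculated from invented constants, and the scatter is random.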